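At late times neither earlier run has quite stopped, but both creep: over the last 20.0 min Tuesday's target gains 0.00470 M and Sunday's 0.00210 M, with the starting material as limiting reagent.

all flasks: starting material 0.250 M; catalyst 0.0250 M
- Tuesday's: partner 0.375 M
- Sunday's: partner 0.750 M
- Friday's: partner 1.30 M; time 140 min

| run | time / min | [target] / M |
|---|---|---|
| Tuesday's run | 23 | 0.0685 |
| Tuesday's run | 47 | 0.1031 |
| Tuesday's run | 70 | 0.1213 |
| Tuesday's run | 93 | 0.1317 |
| Tuesday's run | 120 | 0.1417 |
| Tuesday's run | 140 | 0.1464 |
| Sunday's run | 23 | 0.0879 |
| Sunday's run | 47 | 0.1302 |
| Sunday's run | 70 | 0.1499 |
| Sunday's run | 93 | 0.1617 |
| Sunday's run | 120 | 0.1680 |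
| Sunday's run | 140 | 0.1701 |

(each reading ± 8 × 10⁻⁴ M)

- apparent order in [partner] of the starting rate, round the charge of the Tuesday's run (the rate where two percent of its starting material have turned into target)
- target in the Friday's run at 140 min, as a share of the starting material charged

- Overall: starting material + partner -> target, with catalyst as catalyst.
- Constant volume, constant temperature.
- What is held in complexes is read along with the free species.
- An order is taken over about fifteen percent of the charge, up and down.

Friday's flask repeats the charges of starting material and catalyst, and its 140 min is the last reading time of both runs, so we need no lifetime or rate constant, and we compare the flasks at that one time. We take the missing share, the part of the charged starting material not found as target at that time: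

Tuesday: 41.4 %
Sunday: 32.0 %

We assume that this share follows a power of the charged partner. Going from Sunday to Friday then carries the step from Tuesday to Sunday forward by a factor 0.794. One scatter on Sunday's last reading moves Friday's missing share by 1.80 % of itself, and one on Tuesday's by 0.613 %. A drift of 0.100 in the exponent moves it by 5.50 %, which is more, so the constancy of the exponent is the number that has to be good. We then reckon the missing-share exponent, the power of the charged partner by which the missing share at this time falls:

exponent = ln(Tuesday's share / Sunday's share) / ln(Sunday's partner / Tuesday's partner) = 0.375
Friday's missing share = 26.0 %, so target = 74.0 %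

For the order, the 23 min readings give 0.360 across the step from Tuesday's partner to Sunday's, which we keep as a rough reading, taken later in the runs and over a wider span of partner than the order asked. The forecast, reading the stall as “a catalyst that dies”, gives 0.48 and 74 %.

The flask gives an order of 0.55 and 71.7 % of target.

    catalyst + partner ⇌ catalyst-reagent complex, settled at all times (9.930 M⁻¹)
    catalyst-reagent complex + starting material → target + catalyst (1.218 M⁻¹ min⁻¹)
    2 starting material → homo dimer (0.04398 M⁻¹ min⁻¹)
    2 catalyst ⇌ resting dimer, settled at all times (165.0 M⁻¹)

The homo dimer step by itself gives the charged starting material a first half-life of 45.5 min, shorter than the time asked. Friday's missing share is 28.3 %, and from Sunday to Friday the missing-share exponent comes to 0.223, lower than the 0.375 from Tuesday to Sunday.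

The data were computed for substances that don't exist, noise included.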